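The reckoning of this flask starts from the substrate curve. The curve is taken as first order in substrate and in coupling partner, and either adduct may take a second partner on the way to the double product.

| flask | substrate | coupling partner | remark | time |
|---|---|---|---|---|
| noon | 0.30 M | 0.18 M | run made earlier |  |
| dawn | 0.30 M | 0.72 M | run made earlier |  |
| dusk | 0.15 M | 0.36 M | run made earlier |  |
| flask | 0.30 M | 0.360 M |  | 2.5 d |

- noon (time / d: substrate / %, mono adduct / %): 0.208: 95, 4; 0.333: 91, 5; 0.500: 86, 7; 0.833: 83, 9; 1.67: 72, 8; 2.50: 64, 11
- dawn (time / d: substrate / %, mono adduct / %): 0.417: 68, 17; 0.833: 46, 17; 1.25: 34, 15; 1.67: 28, 10; 2.00: 22, 12; 2.50: 18, 12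
- dusk (time / d: substrate / %, mono adduct / %): 0.208: 90, 7; 0.417: 80, 9; 0.625: 71, 16; 1.25: 55, 14; 2.50: 34, 17

(scatter of a reading: 1.5 percentage points)



- amount of substrate at 2.5 d, in percent of the substrate charged
- amount of mono adduct at 2.5 d, in percent of the substrate charged
- amount of other mono adduct at 2.5 d, in percent of the substrate charged
- amount of double product at 2.5 d, in percent of the substrate charged

The coupling constant, the fractional substrate loss per day per mole per litre of partner present, is read from the dusk run, which has this flask's partner charge. Its reading at 0.417 d, taken against the charged partner, gives 1.49 /M/d, with the scatter of 1.5 percentage points in it. At that same time the dawn run, with twice the partner and twice the substrate, shows a logarithmic loss 1.73 times as large, a ratio of two readings that carry the same scatter.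

The curve in this flask starts with a pseudo-first-order slope of 0.535 /d, a half-life of 1.30 d at the charged partner. Held at that slope, substrate reaches 26.3% at 2.5 d, but the partner falls as it works.

Let the partner cost be the partner spent per substrate lost. The partner-to-substrate ratio then changes from its charged value by the factor exp(k·s·t), where s is the partner charge minus the cost times the substrate charge. A cost of one gives 40.0% substrate at 2.5 d. A cost of two gives 53.0%, on a curve levelling at 40.0%, since the partner charge is less than the 0.600 M that full double addition takes; there the partner is the limiting reagent. Joining the two ends at their midpoint gives 46.5%.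

The forecast argues “so the rate is first order in each reagent”. Its substrate of 45% lies lower than that midpoint, and beside it stand mono adduct 16%, other mono adduct 19% and double product 20%.

The flask gives substrate 42.9%, mono adduct 12.6%, other mono adduct 9.70% and double product 15.3%.

    substrate + coupling partner → mono adduct (k = 1.43 × 10⁻⁵ /M/s)
    substrate + coupling partner → other mono adduct (k = 3.07 × 10⁻⁶ /M/s)
    coupling partner + mono adduct → double product (k = 2.67 × 10⁻⁵ /M/s)
    coupling partner + other mono adduct → double product (k = 1.43 × 10⁻⁶ /M/s)
    mono adduct ⇌ isomer of the product (K = 2.30, k = 1.22 × 10⁻⁵ /s)

The other mono adduct stands 9.3 points below the forecast, and the flask holds 19.6% of isomer of the product at 2.50 d. The amounts left in this flask put the partner cost at 1.27, and with it the coupling constant gives 43.7% substrate. In the neighbour flask with 0.90 M of partner the cost is 1.54, the same constant gives 10.7% substrate, and that flask holds 9.85% of substrate at 2.50 d.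

Readings and results are simulated for substances that don't exist; the scatter is artificial.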